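## Structural features

The target is a 2,3-dimethylchroman-4-one with a fully substituted benzene ring. C5 carries a hydroxyl group hydrogen-bonded to the C4 ketone, C6 a (3R)-octanoic acid chain joined through its C3, C7 a methoxy group and C8 a 3-methylbut-2-enyl (prenyl) group. The pyranone ring holds two adjacent stereocentres, C2 (S, on O1) and C3 (R, alpha to the ketone), with their methyl groups cis. The third centre, the benzylic carbon of the chain (R), is separated from them by the arene, so the two stereochemical problems are independent. The cis pair is the less stable arrangement, and C3 can epimerise by enolisation or by retro-oxa-Michael ring opening, so the finished ring must not meet base. The trisubstituted olefin is sensitive to strong acid and to hydrogenation, and the diazo ketone on the way is sensitive to acid, light and heat. The real difficulty is twofold: six ring positions of a very electron-rich arene must be filled in a defined order, and a contra-thermodynamic cis C2/C3 pair must be made with absolute control. The key step reads O1–C2(H)(CH3) as an O-ethyl group and C3 as the carbon of an alpha-methyl carbenoid, so the C2–C3 bond, the pyranone ring and both ring stereocentres arise in one neutral C–H insertion.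

## Logic of the disconnections

**16 to 15.** The acid O–H is traced back to the O–CH3 bond of a methyl ester. A free acid would quench the Grignard reagent, bind the Lewis acid and capture the carbenoid by O–H insertion. One robust spectator group is then carried from step 2 to the end. The forward step must hydrolyse the ester with a hydroxide source too weakly basic to enolise C4/C3.

**15 to 14.** The C5 O–H is traced back to a C5 O–CH3 bond. A free phenol beside the diazo ketone would give O–H insertion, and an ester or silyl group there would open ylide pathways. Both oxygens ortho to the chain stay identical methyl ethers, so the arene is symmetric until its first substitution. The forward step must cleave one of two aryl methyl ethers, which chelation between the C4 carbonyl and the peri oxygen can provide.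

**14 to 13.** The C2–C3 bond is cut, which opens the pyranone and removes both ring stereocentres. This is the only cut that makes the cis pair under neutral, catalyst-controlled conditions. It leaves a flat diazo ketone with an ortho ethoxy group. The forward step must choose one of two methylene hydrogens, the cis geometry, and the OCH2 over the C5 OCH3. The two methylene hydrogens are diastereotopic only through the remote chain centre, so the catalyst has to make the choice. The prenyl group is placed before this step on purpose: flanking the ethoxy group on its other side, it keeps the ethyl group near the acyl carbon.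

**13 to 11 (through 12).** The C3=N2 bond is cut. The diazo group is introduced last because it would not survive Lewis acid, bromination or hot palladium catalysis. The precursor becomes a plain ethyl ketone. The forward step must activate the ketone CH2 in the presence of the ester CH2, and a safe sulfonyl azide is chosen.

**11 to 9 and 10.** The aryl C8–CH2 bond is cut. Coupling on the ketone avoids any bromination or heating of the epimerisable chromanone. The forward step must couple at a bromide flanked by two alkoxy groups without allylic transposition.

**9 to 8.** The C8–Br bond is cut. Only one ring C–H is left, so no regiochemistry arises. The forward step must brominate the ring faster than the ketone alpha position.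

**8 to 6 and 7.** The aryl–acyl bond (C4a–C4) is cut, which removes C4, C3 and the C3 methyl as one unit. 6 has two equivalent free positions, so a single ketone can form. The forward step must stop at monoacylation and must not cleave an ortho ether.

**6 to 4 and 5.** The benzylic C–C bond to the pentyl group is cut. The chain stereocentre is set on a simple symmetric enoate, where it is the only task of the step. The forward step must add face-selectively in the 1,4 sense to a hindered, electron-rich cinnamate.

**4 to 2 and 3.** The C=C bond is cut, leaving an aldehyde and a two-carbon ester unit. The forward step must give the E-enoate.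

**2 to 1.** The O–CH2 bond of the ethoxy group is cut. The ethyl group is the future C2 and its methyl group, not a protecting group, and it is attached while only one hydroxyl is present. The forward step is a plain O-alkylation of 1.

## Other disconnections considered

**Alternative 1:** The cut lies inside the side chain. The benzylic carbon and its two CH2 neighbours are read as three ring carbons of the symmetric cyclobutanone A2, 3-[4-(benzyloxy)-2,6-dimethoxyphenyl]cyclobutan-1-one. In the forward step, aqueous H2O2 and a chiral BINOL-derived phosphoric acid would convert A2 into the lactone A1, (4R)-4-[4-(benzyloxy)-2,6-dimethoxyphenyl]oxolan-2-one. The acid organises the peroxide adduct so that one of the two enantiotopic CH2 groups migrates to oxygen, which creates the benzylic centre.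

- In its favour: the centre comes from an achiral ketone without an organometallic reagent, and no addition to a deactivated, doubly ortho-substituted cinnamate is needed. The lactone also tells the two arms apart. On the mildness and metal-free setting of this centre the alternative is the equal of step 3 or better.
- Against it here: A2 needs about three steps of its own (methylenation, ketene cycloaddition, dechlorination). In A1 the future pentyl arm is only an oxygen-bearing CH2, so four carbons must still be attached by opening the lactone and an sp3–sp3 coupling beside a branched centre. The electron-rich arene must tolerate peroxide and acid. The oxygen para to the chain carries benzyl, not the ethyl group that the ring closure needs.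
- Comparison: on structure it addresses only the chain centre and leaves the crowded arene and the cis C2/C3 pair unsolved. On mechanism both plans rely on a chiral catalyst choosing between enantiotopic elements, with comparable support. On step economy it should be about four steps longer.

**Alternative 2:** The cut is the benzylic C–CH2 bond together with a temporary O5–acyl bond, so the acid chain is folded onto the C5 oxygen as the dihydrocoumarin A3, (4R)-7-(benzyloxy)-5-methoxy-4-pentyl-3,4-dihydrochromen-2-one. In the forward step Cs2CO3 would expel sulfinate from the phenol sulfone A4, 5-(benzyloxy)-3-methoxy-2-[1-(4-methylbenzenesulfonyl)hexyl]phenol, to release its ortho-quinone methide. A chiral aminoindanol-derived triazolium carbene would turn an activated aryl acetate into an azolium enolate. The enolate adds to the exocyclic carbon, and the phenoxide then attacks the acyl azolium, closing the lactone and releasing the carbene.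

- In its favour: it is metal-free, and the benzylic centre is set while the two oxygens ortho to the chain become different (O5 as lactone oxygen, O7 as methyl ether). The late chelation-controlled demethylation of the chosen plan would not be needed. On this differentiation of O5 from O7 the alternative is better.
- Against it here: a quinone methide with a pentyl group can tautomerise to a vinylphenol, and the unsubstituted acetate-derived enolate is the least reactive of its class. A4 needs an unsymmetrical precursor, so the symmetry that makes ring substitution unambiguous is lost and the two free ring positions of A3 are different. The aryl lactone would not survive Grignard reagents or amide bases. The future O1 again carries benzyl.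
- Comparison: on structure it solves the chain and O5 but not the pyranone. On mechanism it uses organocatalytic enolate addition where the chosen plan uses copper-catalysed alkyl transfer, and neither has support on so hindered a substrate. On step economy the chain costs about the same, but the whole route should be longer because of the protecting-group exchange and regiochemical control.

**Alternative 3:** The cut goes through the benzene ring. In target numbering C7–C8 and C4a–C8a are formed and C6–C7 is closed last. The partners are the cyclobutenone A6, methyl (3R)-3-(2-ethoxy-4-oxocyclobut-2-en-1-yl)octanoate, and the siloxyalkyne A7, triisopropyl[(5-methylhex-4-en-1-yn-1-yl)oxy]silane. In the forward step heat would open A6 by four-electron electrocyclic opening, and the ketene unit would add across the alkyne of A7. The new four-membered ring opens again, and a six-electron electrocyclisation with tautomerisation would give the phenol A5, methyl (3R)-3-[6-ethoxy-2-hydroxy-3-(3-methylbut-2-enyl)-4-(triisopropylsilyloxy)phenyl]octanoate (Danheiser benzannulation).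

- In its favour: it is convergent, and the connectivity of the two partners places every ring substituent, the prenyl group included. No electrophilic substitution, bromination or tin reagent is needed, and three differently masked oxygens result. On regiocontrol of the arene and on avoiding organotin the alternative is better.
- Against it here: the chain stereocentre must already be in A6, next to the ring, and no short asymmetric route to such a cyclobutenone is apparent. A7 is a sensitive reagent. In A5 the ethyl group sits on the oxygen that becomes O5 and the silyl group on the future O1, so the ethoxy group is in the wrong place for a carbenoid closure. The pyranone would have to be closed from a phenol, with weak cis control, and the ethyl ether cleaved at the end. The last ring position (future C4a) would still have to be acylated on a pentasubstituted ring.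
- Comparison: on structure it solves the arene best but neither the chain centre nor the C2/C3 pair. On mechanism the pericyclic cascade is reliable but thermal. On step economy the two partners and the later oxygen manipulations should make it longer than ten steps.

Key step: step 8

Assumption: which enantiomer of the ferrocenyl diphosphine (step 3) and of Rh2(PTTL)4, dirhodium tetrakis(N-phthaloyl-tert-leucinate) (step 8), gives the required sense is settled on a small scale; (S,Rp)-Josiphos and Rh2(S-PTTL)4 are written, and the mirror-image catalyst is taken if the sense proves opposite.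

## Route

Step 1
Reactants: 1 4-hydroxy-2,6-dimethoxybenzaldehyde
Product: 2 4-ethoxy-2,6-dimethoxybenzaldehyde
Conditions: EtI, K2CO3, DMF, 50 °C
Reagents that add atoms: iodoethane, CCI
Why: Williamson ether synthesis; the phenoxide para to the formyl group is alkylated at oxygen, and this ethyl group later supplies C2 and its methyl group.

Step 2
Reactants: 2 4-ethoxy-2,6-dimethoxybenzaldehyde; 3 trimethyl phosphonoacetate
Product: 4 methyl (2E)-3-(4-ethoxy-2,6-dimethoxyphenyl)prop-2-enoate
Conditions: NaH, THF, 0 °C to reflux
Reagents that add atoms: none
Why: Horner–Wadsworth–Emmons olefination; the stabilised phosphonate anion should give the E-enoate, and heating overcomes the two ortho methoxy groups.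

Step 3
Reactants: 4 methyl (2E)-3-(4-ethoxy-2,6-dimethoxyphenyl)prop-2-enoate; 5 pentylmagnesium bromide
Product: 6 methyl (3R)-3-(4-ethoxy-2,6-dimethoxyphenyl)octanoate
Conditions: 5 (1.5 equiv, slow addition), CuBr·SMe2 (5 mol %), (S,Rp)-Josiphos [(S)-1-[(Rp)-2-(diphenylphosphino)ferrocenyl]ethyldicyclohexylphosphine] (6 mol %), t-BuOMe, −78 °C; then MeOH, aq. NH4Cl
Reagents that add atoms: none
Why: Copper-catalysed asymmetric conjugate addition of a Grignard reagent to an α,β-unsaturated methyl ester; the chiral copper–diphosphine complex binds one face of the enoate and delivers the pentyl group to the β-carbon, which sets the benzylic (3R) centre. The aryl group is symmetric, so no regiochemistry is involved.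

Step 4
Reactants: 6 methyl (3R)-3-(4-ethoxy-2,6-dimethoxyphenyl)octanoate; 7 propanoyl chloride
Product: 8 methyl (3R)-3-(4-ethoxy-2,6-dimethoxy-3-propanoylphenyl)octanoate
Conditions: SnCl4 (2 equiv), CH2Cl2, −20 to 0 °C
Reagents that add atoms: none
Why: Friedel–Crafts acylation; the two free ring positions of 6 are equivalent and each lies between two alkoxy groups, so one ketone should form, and its acyl group slows a second acylation. The low temperature avoids chelation-assisted ether cleavage.

Step 5
Reactants: 8 methyl (3R)-3-(4-ethoxy-2,6-dimethoxy-3-propanoylphenyl)octanoate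
Product: 9 methyl (3R)-3-(3-bromo-4-ethoxy-2,6-dimethoxy-5-propanoylphenyl)octanoate
Conditions: NBS (1.05 equiv), MeCN, 0 °C, dark
Reagents that add atoms: N-bromosuccinimide, O=C1CCC(=O)N1Br
Why: Electrophilic aromatic bromination; the single remaining ring C–H is ortho to two alkoxy groups and para to the third, so it should react faster than the ketone α-position.

Step 6
Reactants: 9 methyl (3R)-3-(3-bromo-4-ethoxy-2,6-dimethoxy-5-propanoylphenyl)octanoate; 10 tributyl(3-methylbut-2-en-1-yl)stannane
Product: 11 methyl (3R)-3-[4-ethoxy-2,6-dimethoxy-3-(3-methylbut-2-en-1-yl)-5-propanoylphenyl]octanoate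
Conditions: Pd2(dba)3 (2.5 mol %), P(t-Bu)3 (10 mol %), CsF (2.2 equiv), 1,4-dioxane, 90 °C
Reagents that add atoms: none
Why: Stille coupling; the bulky electron-rich phosphine enables oxidative addition of the hindered, electron-rich bromide to zerovalent palladium, and fluoride activates the stannane. Reductive elimination at the less substituted allyl terminus should give the linear prenyl arene.

Step 7
Reactants: 11 methyl (3R)-3-[4-ethoxy-2,6-dimethoxy-3-(3-methylbut-2-en-1-yl)-5-propanoylphenyl]octanoate
Product: 13 methyl (3R)-3-[3-(2-diazopropanoyl)-4-ethoxy-2,6-dimethoxy-5-(3-methylbut-2-en-1-yl)phenyl]octanoate, via trifluoroacetyl diketone 12 (not isolated)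
Conditions: LiN(SiMe3)2 (1.1 equiv), THF, −78 °C; CF3CO2CH2CF3, −78 °C; then 4-acetamidobenzenesulfonyl azide, Et3N, H2O (1 equiv), MeCN, rt
Reagents that add atoms: 4-acetamidobenzenesulfonyl azide, CC(=O)Nc1ccc(cc1)S(=O)(=O)N=[N+]=[N-]; 2,2,2-trifluoroethyl trifluoroacetate, FC(F)(F)COC(=O)C(F)(F)F (its atoms stay only in 12)
Why: Detrifluoroacetylative diazo transfer, a Regitz-type transfer to an activated ketone; the amide base removes a proton from the ketone CH2 in preference to the less acidic ester CH2, and C-trifluoroacetylation gives 12. The sulfonyl azide then transfers N2 with loss of the trifluoroacetyl group as an N-acylsulfonamide, and the chain stereocentre is not involved.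

Step 8
Reactants: 13 methyl (3R)-3-[3-(2-diazopropanoyl)-4-ethoxy-2,6-dimethoxy-5-(3-methylbut-2-en-1-yl)phenyl]octanoate
Product: 14 methyl (3R)-3-[(2S,3R)-5,7-dimethoxy-2,3-dimethyl-8-(3-methylbut-2-en-1-yl)-4-oxo-3,4-dihydro-2H-chromen-6-yl]octanoate
Conditions: Rh2(S-PTTL)4 (2 mol %), 4 Å MS, toluene, −40 to 0 °C, slow addition of 13
Reagents that add atoms: none
Why: Rh2(S-PTTL)4 adds to the diazo carbon of 13, N2 leaves, and an electrophilic dirhodium carbenoid stands at the future C3. This carbon inserts into one C–H bond of the ortho OCH2CH3 group in a concerted, asynchronous three-centre transition state, which creates C2–C3 and frees the catalyst; the closest known reaction type is the chiral dirhodium carboxylate-catalysed intramolecular C–H insertion of 2-alkoxyaryl α-diazo ketones to cis-2,3-disubstituted chroman-4-ones. The pyranone (O1, C2, C3, C4, C4a, C8a) closes by this C2–C3 bond through a six-membered transition state; a five-membered mode would need attack at O1 itself and a seven-membered mode the unactivated CH3. C2: the two methylene hydrogens are diastereotopic only through the remote chain centre, so the choice between them, and hence (2S), is made by the chiral carboxylate pocket. C3: its configuration is fixed in the same event by the orientation of the carbenoid methyl group relative to the C2 methyl group in the compact transition state, cis being the kinetic outcome of this insertion class, and the base-free medium keeps it. Site selectivity for OCH2 over the C5 OCH3, which is also a six-membered mode, rests on the higher reactivity of a secondary α-oxygen C–H bond and on the C8 prenyl group, which blocks the far side of O1 and holds the ethyl group near the acyl carbon. Chemoselectivity over 1,2-hydride shift and oxonium ylide formation rests on the bulky phthalimido carboxylates and the low temperature; slow addition suppresses carbene dimerisation and bimolecular cyclopropanation of the olefin, which like the chain is meta to the carbenoid-bearing carbon and cannot reach it within the molecule.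

Step 9
Reactants: 14 methyl (3R)-3-[(2S,3R)-5,7-dimethoxy-2,3-dimethyl-8-(3-methylbut-2-en-1-yl)-4-oxo-3,4-dihydro-2H-chromen-6-yl]octanoate
Product: 15 methyl (3R)-3-[(2S,3R)-5-hydroxy-7-methoxy-2,3-dimethyl-8-(3-methylbut-2-en-1-yl)-4-oxo-3,4-dihydro-2H-chromen-6-yl]octanoate
Conditions: BCl3 (1.2 equiv), CH2Cl2, −78 °C; then MeOH and pH 7 buffer at −78 °C
Reagents that add atoms: none
Why: Chelation-controlled ether cleavage; BCl3 bridges the C4 carbonyl oxygen and the peri C5 methoxy oxygen, and chloride removes that methyl group by SN2, while the C7 methoxy group and the ring oxygen cannot chelate and should stay. No base is present, so the cis C2/C3 pair should be kept, and at −78 °C the olefin should be left alone.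

Step 10
Reactants: 15 methyl (3R)-3-[(2S,3R)-5-hydroxy-7-methoxy-2,3-dimethyl-8-(3-methylbut-2-en-1-yl)-4-oxo-3,4-dihydro-2H-chromen-6-yl]octanoate
Product: 16 (3R)-3-[(2S,3R)-5-hydroxy-7-methoxy-2,3-dimethyl-8-(3-methylbut-2-en-1-yl)-4-oxo-3,4-dihydro-2H-chromen-6-yl]octanoic acid
Conditions: Me3SnOH (5 equiv), 1,2-dichloroethane, 70 °C; then dilute aq. HCl
Reagents that add atoms: trimethyltin hydroxide, C[Sn](C)(C)O
Why: Ester hydrolysis with trimethyltin hydroxide; the tin-bound hydroxide attacks the ester carbonyl but is too weakly basic to enolise the ketone, the more so as the C5 phenol is held as its phenoxide, so C3 should keep its configuration. Dilute acid releases the acid.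

## Compound list

1 | 4-hydroxy-2,6-dimethoxybenzaldehyde | O=Cc1c(OC)cc(O)cc1OC | starting material
2 | 4-ethoxy-2,6-dimethoxybenzaldehyde | O=Cc1c(OC)cc(OCC)cc1OC | intermediate
3 | trimethyl phosphonoacetate | COC(=O)CP(=O)(OC)OC | starting material
4 | methyl (2E)-3-(4-ethoxy-2,6-dimethoxyphenyl)prop-2-enoate | COC(=O)/C=C/c1c(OC)cc(OCC)cc1OC | intermediate
5 | pentylmagnesium bromide | CCCCC[Mg]Br | starting material
6 | methyl (3R)-3-(4-ethoxy-2,6-dimethoxyphenyl)octanoate | CCCCC[C@H](CC(=O)OC)c1c(OC)cc(OCC)cc1OC | intermediate
7 | propanoyl chloride | CCC(=O)Cl | starting material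
8 | methyl (3R)-3-(4-ethoxy-2,6-dimethoxy-3-propanoylphenyl)octanoate | CCCCC[C@H](CC(=O)OC)c1c(OC)c(C(=O)CC)c(OCC)cc1OC | intermediate
9 | methyl (3R)-3-(3-bromo-4-ethoxy-2,6-dimethoxy-5-propanoylphenyl)octanoate | CCCCC[C@H](CC(=O)OC)c1c(OC)c(C(=O)CC)c(OCC)c(Br)c1OC | intermediate
10 | tributyl(3-methylbut-2-en-1-yl)stannane | CCCC[Sn](CCCC)(CCCC)CC=C(C)C | starting material
11 | methyl (3R)-3-[4-ethoxy-2,6-dimethoxy-3-(3-methylbut-2-en-1-yl)-5-propanoylphenyl]octanoate | CCCCC[C@H](CC(=O)OC)c1c(OC)c(C(=O)CC)c(OCC)c(CC=C(C)C)c1OC | intermediate
12 | methyl (3R)-3-[4-ethoxy-2,6-dimethoxy-3-(3-methylbut-2-en-1-yl)-5-(4,4,4-trifluoro-2-methyl-3-oxobutanoyl)phenyl]octanoate (epimers at the new CH) | CCCCC[C@H](CC(=O)OC)c1c(OC)c(C(=O)C(C)C(=O)C(F)(F)F)c(OCC)c(CC=C(C)C)c1OC | intermediate (not isolated)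
13 | methyl (3R)-3-[3-(2-diazopropanoyl)-4-ethoxy-2,6-dimethoxy-5-(3-methylbut-2-en-1-yl)phenyl]octanoate | CCCCC[C@H](CC(=O)OC)c1c(OC)c(C(=O)C(C)=[N+]=[N-])c(OCC)c(CC=C(C)C)c1OC | intermediate
14 | methyl (3R)-3-[(2S,3R)-5,7-dimethoxy-2,3-dimethyl-8-(3-methylbut-2-en-1-yl)-4-oxo-3,4-dihydro-2H-chromen-6-yl]octanoate | CCCCC[C@H](CC(=O)OC)c1c(OC)c2c(c(CC=C(C)C)c1OC)O[C@@H](C)[C@@H](C)C2=O | intermediate
15 | methyl (3R)-3-[(2S,3R)-5-hydroxy-7-methoxy-2,3-dimethyl-8-(3-methylbut-2-en-1-yl)-4-oxo-3,4-dihydro-2H-chromen-6-yl]octanoate | CCCCC[C@H](CC(=O)OC)c1c(O)c2c(c(CC=C(C)C)c1OC)O[C@@H](C)[C@@H](C)C2=O | intermediate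
16 | (3R)-3-[(2S,3R)-5-hydroxy-7-methoxy-2,3-dimethyl-8-(3-methylbut-2-en-1-yl)-4-oxo-3,4-dihydro-2H-chromen-6-yl]octanoic acid | CCCCC[C@H](CC(=O)O)c1c(O)c2c(c(CC=C(C)C)c1OC)O[C@@H](C)[C@@H](C)C2=O | target

## Step count and least certain steps

Total step count: 10. Longest linear sequence: 10 steps (1 to 16).

**Step 8 (key step).** The most likely failure is migration of a hydrogen from the carbenoid methyl group outrunning insertion, so that material is lost as an aryl vinyl ketone. The second is poor discrimination between the two methylene hydrogens, or between cis and trans, at so crowded a site. The cause is that an α-alkyl carbenoid carries β-hydrogens and both ortho groups are ethers. The fallback sets out from 6 and returns at 14. It removes the methyl group from the carbenoid and brings it in afterwards.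
- Acetyl chloride and SnCl4 convert 6 into methyl (3R)-3-(3-acetyl-4-ethoxy-2,6-dimethoxyphenyl)octanoate F1.
- NBS gives methyl (3R)-3-(3-acetyl-5-bromo-4-ethoxy-2,6-dimethoxyphenyl)octanoate F2.
- The Stille coupling with 10 under the step 6 conditions gives methyl (3R)-3-[3-acetyl-4-ethoxy-2,6-dimethoxy-5-(3-methylbut-2-en-1-yl)phenyl]octanoate F3.
- LiN(SiMe3)2 and CF3CO2CH2CF3 give in the flask methyl (3R)-3-[4-ethoxy-2,6-dimethoxy-3-(3-methylbut-2-en-1-yl)-5-(4,4,4-trifluoro-3-oxobutanoyl)phenyl]octanoate F4.
- The sulfonyl azide and Et3N convert F4 into methyl (3R)-3-[3-(2-diazoacetyl)-4-ethoxy-2,6-dimethoxy-5-(3-methylbut-2-en-1-yl)phenyl]octanoate F5.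
- The same dirhodium catalyst should give, from a carbenoid without β-hydrogens, methyl (3R)-3-[(2S)-5,7-dimethoxy-2-methyl-8-(3-methylbut-2-en-1-yl)-4-oxo-3,4-dihydro-2H-chromen-6-yl]octanoate F6.
- LiN(SiMe3)2 and MeI at −78 °C give methyl (3R)-3-[(2S,3S)-5,7-dimethoxy-2,3-dimethyl-8-(3-methylbut-2-en-1-yl)-4-oxo-3,4-dihydro-2H-chromen-6-yl]octanoate F7. Its C3 configuration does not matter.
- LiN(i-Pr)2 at −78 °C followed by a hindered phenol should give 14. In the enolate the C2 methyl group sits pseudo-axial to avoid allylic 1,2-strain, and the proton enters anti to it, which places the C3 methyl group cis.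

**Step 3.** The likely failure is slow conjugate addition with erosion of facial selectivity and competing 1,2-addition. The cause is that the β-carbon is shielded by two ortho methoxy groups and deactivated by three donor oxygens. The fallback sets out from 4 and returns at 6. It replaces catalyst control by a covalently bound auxiliary on a more electrophilic imide.
- LiOH in aqueous THF gives (2E)-3-(4-ethoxy-2,6-dimethoxyphenyl)prop-2-enoic acid F8.
- Pivaloyl chloride and Et3N, then (4R)-4-phenyl-1,3-oxazolidin-2-one and LiCl, give (4R)-3-[(2E)-3-(4-ethoxy-2,6-dimethoxyphenyl)prop-2-enoyl]-4-phenyl-1,3-oxazolidin-2-one F9.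
- 5 with CuBr·SMe2 in THF at −40 °C should add anti to the phenyl group of the magnesium-chelated s-cis conformer. This gives (4R)-3-[(3R)-3-(4-ethoxy-2,6-dimethoxyphenyl)octanoyl]-4-phenyl-1,3-oxazolidin-2-one F10.
- MeOMgBr in MeOH at 0 °C gives 6 and returns the auxiliary.

**Step 6.** The likely failures are sluggish oxidative addition and transmetalation at a bromide flanked by two alkoxy groups, and allylic transposition during transfer of the prenyl group. Transposition would give the branched isomer, or the double bond could move into conjugation. The fallback sets out from 9 and returns at 11. It transfers an allyl group, which has no regiochemical ambiguity, and builds the trisubstituted olefin afterwards.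
- Suzuki–Miyaura coupling with allylboronic acid pinacol ester (Pd(OAc)2, SPhos, K3PO4, THF/H2O, 60 °C) gives methyl (3R)-3-[4-ethoxy-2,6-dimethoxy-3-(prop-2-en-1-yl)-5-propanoylphenyl]octanoate F11.
- Cross-metathesis with excess 2-methylbut-2-ene and the second-generation Grubbs catalyst, (H2IMes)(PCy3)Cl2Ru=CHPh, in CH2Cl2 at 40 °C gives 11.

**Step 7.** The likely failures are competing deprotonation at the ester CH2 and O- in place of C-acylation of the hindered, twisted enolate, either of which leaves the diazo transfer incomplete. The fallback sets out from 11 and returns at 13. It replaces the lithium enolate by soft enolisation and isolates a stable diketone.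
- MgBr2·OEt2, i-Pr2NEt and benzoyl chloride in CH2Cl2 give methyl (3R)-3-[4-ethoxy-2,6-dimethoxy-3-(3-methylbut-2-en-1-yl)-5-(2-methyl-3-oxo-3-phenylpropanoyl)phenyl]octanoate F12.
- 4-Acetamidobenzenesulfonyl azide and DBU in MeCN at 0 °C give 13 by debenzoylative diazo transfer. The unhindered benzoyl group, not the doubly ortho-substituted aroyl group, should be the one expelled.

**Step 9.** The likely failures are addition of HCl, formed from BCl3 and traces of water, to the trisubstituted olefin, and loss of the cis relationship through enolisation of the boron-chelated ketone. The fallback sets out from 9 and returns at 15. It cleaves the ether before the olefin is present.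
- The step 7 conditions give in the flask methyl (3R)-3-[3-bromo-4-ethoxy-2,6-dimethoxy-5-(4,4,4-trifluoro-2-methyl-3-oxobutanoyl)phenyl]octanoate F13.
- Diazo transfer then gives methyl (3R)-3-[3-bromo-5-(2-diazopropanoyl)-4-ethoxy-2,6-dimethoxyphenyl]octanoate F14.
- The step 8 conditions give methyl (3R)-3-[(2S,3R)-8-bromo-5,7-dimethoxy-2,3-dimethyl-4-oxo-3,4-dihydro-2H-chromen-6-yl]octanoate F15.
- BCl3 at −78 °C gives methyl (3R)-3-[(2S,3R)-8-bromo-5-hydroxy-7-methoxy-2,3-dimethyl-4-oxo-3,4-dihydro-2H-chromen-6-yl]octanoate F16.
- A fluoride-free Stille coupling with 10 (Pd2(dba)3, P(t-Bu)3, toluene, 80 °C) gives 15.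

## Further compounds

F1 | step 8 | methyl (3R)-3-(3-acetyl-4-ethoxy-2,6-dimethoxyphenyl)octanoate | CCCCC[C@H](CC(=O)OC)c1c(OC)c(C(C)=O)c(OCC)cc1OC
F2 | step 8 | methyl (3R)-3-(3-acetyl-5-bromo-4-ethoxy-2,6-dimethoxyphenyl)octanoate | CCCCC[C@H](CC(=O)OC)c1c(OC)c(C(C)=O)c(OCC)c(Br)c1OC
F3 | step 8 | methyl (3R)-3-[3-acetyl-4-ethoxy-2,6-dimethoxy-5-(3-methylbut-2-en-1-yl)phenyl]octanoate | CCCCC[C@H](CC(=O)OC)c1c(OC)c(C(C)=O)c(OCC)c(CC=C(C)C)c1OC
F4 | step 8 | methyl (3R)-3-[4-ethoxy-2,6-dimethoxy-3-(3-methylbut-2-en-1-yl)-5-(4,4,4-trifluoro-3-oxobutanoyl)phenyl]octanoate | CCCCC[C@H](CC(=O)OC)c1c(OC)c(C(=O)CC(=O)C(F)(F)F)c(OCC)c(CC=C(C)C)c1OC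
F5 | step 8 | methyl (3R)-3-[3-(2-diazoacetyl)-4-ethoxy-2,6-dimethoxy-5-(3-methylbut-2-en-1-yl)phenyl]octanoate | CCCCC[C@H](CC(=O)OC)c1c(OC)c(C(=O)C=[N+]=[N-])c(OCC)c(CC=C(C)C)c1OC
F6 | step 8 | methyl (3R)-3-[(2S)-5,7-dimethoxy-2-methyl-8-(3-methylbut-2-en-1-yl)-4-oxo-3,4-dihydro-2H-chromen-6-yl]octanoate | CCCCC[C@H](CC(=O)OC)c1c(OC)c2c(c(CC=C(C)C)c1OC)O[C@@H](C)CC2=O
F7 | step 8 | methyl (3R)-3-[(2S,3S)-5,7-dimethoxy-2,3-dimethyl-8-(3-methylbut-2-en-1-yl)-4-oxo-3,4-dihydro-2H-chromen-6-yl]octanoate | CCCCC[C@H](CC(=O)OC)c1c(OC)c2c(c(CC=C(C)C)c1OC)O[C@@H](C)[C@H](C)C2=O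
F8 | step 3 | (2E)-3-(4-ethoxy-2,6-dimethoxyphenyl)prop-2-enoic acid | OC(=O)/C=C/c1c(OC)cc(OCC)cc1OC
F9 | step 3 | (4R)-3-[(2E)-3-(4-ethoxy-2,6-dimethoxyphenyl)prop-2-enoyl]-4-phenyl-1,3-oxazolidin-2-one | O=C(/C=C/c1c(OC)cc(OCC)cc1OC)N1[C@H](c2ccccc2)COC1=O
F10 | step 3 | (4R)-3-[(3R)-3-(4-ethoxy-2,6-dimethoxyphenyl)octanoyl]-4-phenyl-1,3-oxazolidin-2-one | CCCCC[C@H](CC(=O)N1[C@H](c2ccccc2)COC1=O)c1c(OC)cc(OCC)cc1OC
F11 | step 6 | methyl (3R)-3-[4-ethoxy-2,6-dimethoxy-3-(prop-2-en-1-yl)-5-propanoylphenyl]octanoate | CCCCC[C@H](CC(=O)OC)c1c(OC)c(C(=O)CC)c(OCC)c(CC=C)c1OC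
F12 | step 7 | methyl (3R)-3-[4-ethoxy-2,6-dimethoxy-3-(3-methylbut-2-en-1-yl)-5-(2-methyl-3-oxo-3-phenylpropanoyl)phenyl]octanoate | CCCCC[C@H](CC(=O)OC)c1c(OC)c(C(=O)C(C)C(=O)c2ccccc2)c(OCC)c(CC=C(C)C)c1OC
F13 | step 9 | methyl (3R)-3-[3-bromo-4-ethoxy-2,6-dimethoxy-5-(4,4,4-trifluoro-2-methyl-3-oxobutanoyl)phenyl]octanoate | CCCCC[C@H](CC(=O)OC)c1c(OC)c(C(=O)C(C)C(=O)C(F)(F)F)c(OCC)c(Br)c1OC
F14 | step 9 | methyl (3R)-3-[3-bromo-5-(2-diazopropanoyl)-4-ethoxy-2,6-dimethoxyphenyl]octanoate | CCCCC[C@H](CC(=O)OC)c1c(OC)c(C(=O)C(C)=[N+]=[N-])c(OCC)c(Br)c1OC
F15 | step 9 | methyl (3R)-3-[(2S,3R)-8-bromo-5,7-dimethoxy-2,3-dimethyl-4-oxo-3,4-dihydro-2H-chromen-6-yl]octanoate | CCCCC[C@H](CC(=O)OC)c1c(OC)c2c(c(Br)c1OC)O[C@@H](C)[C@@H](C)C2=O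
F16 | step 9 | methyl (3R)-3-[(2S,3R)-8-bromo-5-hydroxy-7-methoxy-2,3-dimethyl-4-oxo-3,4-dihydro-2H-chromen-6-yl]octanoate | CCCCC[C@H](CC(=O)OC)c1c(O)c2c(c(Br)c1OC)O[C@@H](C)[C@@H](C)C2=O
A1 | alternative 1 | (4R)-4-[4-(benzyloxy)-2,6-dimethoxyphenyl]oxolan-2-one | O1C[C@H](CC1=O)c2c(OC)cc(OCc3ccccc3)cc2OC
A2 | alternative 1 | 3-[4-(benzyloxy)-2,6-dimethoxyphenyl]cyclobutan-1-one | O=C1CC(C1)c1c(OC)cc(OCc2ccccc2)cc1OC
A3 | alternative 2 | (4R)-7-(benzyloxy)-5-methoxy-4-pentyl-3,4-dihydrochromen-2-one | CCCCC[C@@H]1CC(=O)Oc2cc(OCc3ccccc3)cc(OC)c21
A4 | alternative 2 | 5-(benzyloxy)-3-methoxy-2-[1-(4-methylbenzenesulfonyl)hexyl]phenol | CCCCCC(c1c(O)cc(OCc2ccccc2)cc1OC)S(=O)(=O)c1ccc(C)cc1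
A5 | alternative 3 | methyl (3R)-3-[6-ethoxy-2-hydroxy-3-(3-methylbut-2-enyl)-4-(triisopropylsilyloxy)phenyl]octanoate | CCCCC[C@H](CC(=O)OC)c1c(O)c(CC=C(C)C)c(O[Si](C(C)C)(C(C)C)C(C)C)cc1OCC
A6 | alternative 3 | methyl (3R)-3-(2-ethoxy-4-oxocyclobut-2-en-1-yl)octanoate | CCCCC[C@H](CC(=O)OC)C1C(OCC)=CC1=O
A7 | alternative 3 | triisopropyl[(5-methylhex-4-en-1-yn-1-yl)oxy]silane | CC(C)=CCC#CO[Si](C(C)C)(C(C)C)C(C)C
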